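Rings B and C are each cut at C1'–C2' and C3'–C4'. This removes C2'(O)–C3'(CH3) as 1-(triisopropylsiloxy)propyne and leaves C4', C5', C6' and C1' as a cyclobutenone on the bridge carbon. Heating precursor 11 with this alkyne is a twofold Danheiser benzannulation that builds both side rings at once. Precursor 11 is the benzyl-protected (R)-acyl ring A core with two 3-siloxycyclobut-2-enon-2-ylmethyl arms. The feature exploited is the C3' methyl between the oxygens on C2' and C4'. The former ketene oxygen ends up as the single unprotected phenol on C4', the one position that needs OCH3. That phenol also steers iodination to C5', so the acetyl groups enter by neutral Stille coupling.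

Key step: step 7

Locants:
- Ring A: C1 acyl, C2/C4/C6 oxygen, C3/C5 bridge CH2.
- Rings B and C: C1' bridge, C2' OH, C3' CH3, C4' OCH3, C5' acetyl, C6' OH.

Assumptions:
- (R)-2-Methylbutanoic acid and cyclobutane-1,3-dione are bought. The dione is stored cold and reacts as its enol.
- Intermediates of twofold steps that are not isolated are drawn with both arms at the same stage.
- The single (R) centre comes from 1. Its integrity should be checked by chiral HPLC at 4 and at 7.

Step 1
Reactants: 1 (R)-2-methylbutanoic acid; 2 phloroglucinol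
Product: 4 (R)-2-methyl-1-(2,4,6-trihydroxyphenyl)butan-1-one, via acid chloride 3 (not isolated)
Conditions: (COCl)2, cat. DMF, CH2Cl2, 0 °C to rt; then 2, AlCl3 (4 equiv), CH2Cl2–PhNO2, 0 to 40 °C; 1 M HCl work-up
Reagents that add atoms: oxalyl chloride, O=C(Cl)C(Cl)=O (supplies the chlorine of 3 only)
Why: Friedel–Crafts C-acylation of the strongly activated ring should stop after one acyl group because the aluminium chelate of 4 is deactivated, and the (R) centre is carried over from 1 because neither the base-free chloride formation nor the acylation offers a ketene or enolate pathway.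

Step 2
Reactants: 4 (R)-2-methyl-1-(2,4,6-trihydroxyphenyl)butan-1-one
Product: 6 (R)-2,4,6-trihydroxy-5-(2-methylbutanoyl)benzene-1,3-dicarbaldehyde, via bis(chloro ether) 5 (not isolated)
Conditions: Cl2CHOMe (5 equiv), TiCl4 (6 equiv), CH2Cl2, −10 °C to rt; then ice, 1 M HCl
Reagents that add atoms: dichloromethyl methyl ether, COC(Cl)Cl; water, O
Why: In this Rieche formylation the titanium phenolates of 4 guide the electrophile to the two remaining ring carbons C3 and C5, hydrolysis of 5 frees the aldehydes, and the cold base-free medium should leave the α-stereocentre untouched.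

Step 3
Reactants: 6 (R)-2,4,6-trihydroxy-5-(2-methylbutanoyl)benzene-1,3-dicarbaldehyde
Product: 7 (R)-2,4,6-tris(benzyloxy)-5-(2-methylbutanoyl)benzene-1,3-dicarbaldehyde
Conditions: BnBr (4.5 equiv), K2CO3 (6 equiv), DMF, 50 °C
Reagents that add atoms: benzyl bromide, BrCc1ccccc1
Why: In this Williamson etherification every ring carbon of 6 is already substituted, so the C-benzylation typical of phloroglucinols has no open site, and carbonate is too weak to enolise the hindered ketone.

Step 4
Reactants: 7 (R)-2,4,6-tris(benzyloxy)-5-(2-methylbutanoyl)benzene-1,3-dicarbaldehyde; 8 cyclobutane-1,3-dione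
Product: 10 (R)-1-{2,4,6-tris(benzyloxy)-3,5-bis[(2-hydroxy-4-oxocyclobut-1-en-1-yl)methyl]phenyl}-2-methylbutan-1-one, via bis(alkylidene dione) 9 (not isolated)
Conditions: 8 (2.4 equiv), Hantzsch ester (2.4 equiv), L-proline (20 mol %), MeCN–CH2Cl2, rt; cold NaHCO3 extraction, re-acidification
Reagents that add atoms: none
Why: This is the organocatalytic three-component reductive alkylation of a cyclic 1,3-dione (Knoevenagel condensation, then Hantzsch ester transfer hydrogenation), in which the acidic enol 8 condenses through the proline iminium ion of each aldehyde, the push–pull alkylidene 9 should accept hydride at the benzylic carbon faster than it adds a second dione, and the shielded ring A ketone neither condenses nor enolises.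

Step 5
Reactants: 10 bis(enol) of step 4
Product: 11 (R)-1-{2,4,6-tris(benzyloxy)-3,5-bis[[4-oxo-2-(triisopropylsiloxy)cyclobut-1-en-1-yl]methyl]phenyl}-2-methylbutan-1-one
Conditions: TIPSCl (2.4 equiv), imidazole (5 equiv), CH2Cl2, 0 °C to rt; filtration through Et3N-washed silica, used at once
Reagents that add atoms: chlorotriisopropylsilane, CC(C)[Si](Cl)(C(C)C)C(C)C
Why: This is O-silylation of a vinylogous acid, analogous to silyl ester formation, in which the two oxygens of each symmetric dione are equivalent so only one regioisomer can form, the bulky silyl group slows hydrolysis, and TIPSCl with imidazole is too mild to silylate the ring A ketone through its enol.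

Step 6
Reactants: 12 ethyl acetate
Product: 15 1-(triisopropylsiloxy)propyne, via dibromo enolate 13 (not isolated), via lithium ynolate 14 (not isolated)
Conditions: CH2Br2, lithium 2,2,6,6-tetramethylpiperidide (2.2 equiv), THF, −78 °C; 12; then n-BuLi, −78 °C to rt; then TIPSCl, −78 °C to rt; distillation
Reagents that add atoms: dibromomethane, BrCBr; chlorotriisopropylsilane, CC(C)[Si](Cl)(C(C)C)C(C)C; lithium 2,2,6,6-tetramethylpiperidide, [Li]N1C(C)(C)CCCC1(C)C (lithium of 13 and 14 only)
Why: This is a Kowalski ester homologation stopped at the ynolate, in which dibromomethyllithium adds to the ester, enolate 13 undergoes bromine–lithium exchange and a 1,2-methyl shift to 14, and the bulky silyl chloride should capture 14 on oxygen and not on carbon.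

Step 7
Reactants: 11 bis(3-siloxycyclobutenone) core; 15 1-(triisopropylsiloxy)propyne
Product: 20 (R)-1-{2,4,6-tris(benzyloxy)-3,5-bis[[4-hydroxy-3-methyl-2,6-bis(triisopropylsiloxy)phenyl]methyl]phenyl}-2-methylbutan-1-one, via bis(vinylketene) 16 (not isolated), via bis(alkenylcyclobutenone) 17 (not isolated), via bis(dienylketene) 18 (not isolated), via bis(cyclohexadienone) 19 (not isolated)
Conditions: 15 (6 equiv), degassed toluene, 110 °C, slow addition of 11 by syringe pump; then 140 °C, sealed tube, argon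
Reagents that add atoms: none
Why: Each arm opens by a thermal four-electron electrocyclic reaction (breaking C4'–C5') to the siloxy vinylketene 16, whose ketene C=C takes up the electron-rich alkyne 15 in a [2+2] cycloaddition to give 17, which creates C3'–C4' and C1'–C2'. A second four-electron opening breaks the old C4'–C1' bond to give dienylketene 18, and ring B and ring C are then each closed by a six-electron electrocyclisation that re-forms C4'–C5', after which dienone 19 tautomerises to the phenol. The closest known reaction type is the Danheiser benzannulation of cyclobutenones with triisopropylsiloxyalkynes to resorcinol monosilyl ethers, run here twice on one core and with an oxygen substituent on the cyclobutenone. No stereocentre is created in 20 (the quaternary carbon of 17 is transient), and the (R) centre next to the hindered ketone only experiences neutral heating. The selectivity needed is the orientation of the [2+2] step, which polarity secures because the methyl-bearing β-carbon of the ynol ether is its nucleophilic end and attacks the electrophilic ketene carbonyl carbon, placing the free hydroxyl on C4' beside C3'–CH3 and the alkyne oxygen on C2'. Excess 15 and slow addition of 11 keep the ketene dilute, so capture by product phenol or by a neighbouring benzyloxy oxygen should not compete.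

Step 8
Reactants: 20 trimer with free C4' phenols
Product: 21 (R)-1-{2,4,6-tris(benzyloxy)-3,5-bis[[4-hydroxy-3-iodo-5-methyl-2,6-bis(triisopropylsiloxy)phenyl]methyl]phenyl}-2-methylbutan-1-one (iodine on C5' of rings B and C)
Conditions: N-iodosuccinimide (2.1 equiv), CH2Cl2, −20 to 0 °C, dark
Reagents that add atoms: N-iodosuccinimide, O=C1CCC(=O)N1I
Why: In this electrophilic aromatic iodination C5' is the only unsubstituted carbon of the two activated rings and lies ortho to the free C4' hydroxyl, whereas C1' is shielded by two siloxy groups, ring A is fully substituted and the benzyl rings are unactivated.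

Step 9
Reactants: 21 bis(iodophenol)
Product: 22 (R)-1-{2,4,6-tris(benzyloxy)-3,5-bis[[3-iodo-4-methoxy-5-methyl-2,6-bis(triisopropylsiloxy)phenyl]methyl]phenyl}-2-methylbutan-1-one
Conditions: MeI (6 equiv), K2CO3 (4 equiv), dry acetone, rt to 40 °C
Reagents that add atoms: iodomethane, CI
Why: In this Williamson O-methylation the two C4' phenols are the only free hydroxyls, the siloxy groups sit meta to them so no silyl migration is possible, and dry carbonate should spare both the aryl silyl ethers and the α-stereocentre.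

Step 10
Reactants: 22 bis(aryl iodide)
Product: 24 (R)-1-{2,4,6-tris(benzyloxy)-3,5-bis[[3-acetyl-4-methoxy-5-methyl-2,6-bis(triisopropylsiloxy)phenyl]methyl]phenyl}-2-methylbutan-1-one, via bis(enol ether) 23 (not isolated)
Conditions: Bu3SnC(OEt)=CH2 (3 equiv), PdCl2(PPh3)2 (10 mol %), toluene, 100 °C; then 1 M HCl, THF, rt
Reagents that add atoms: tributyl(1-ethoxyvinyl)stannane, C=C(OCC)[Sn](CCCC)(CCCC)CCCC; water, O
Why: Stille coupling with an acetyl anion equivalent followed by brief enol ether hydrolysis puts the acetyl groups on C5' without any Lewis acid, so the acid-labile diarylmethane bridges, the benzyl and silyl ethers and the stereocentre should all survive.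

Step 11
Reactants: 24 bis(acetyl) tetrasilyl ether
Product: 25 (R)-1-{3,5-bis[(3-acetyl-2,6-dihydroxy-4-methoxy-5-methylphenyl)methyl]-2,4,6-tris(benzyloxy)phenyl}-2-methylbutan-1-one
Conditions: Bu4NF (5 equiv), AcOH (5 equiv), THF, 0 °C
Reagents that add atoms: none
Why: Fluoride cleaves aryl silyl ethers quickly, and the acetic acid buffer keeps the medium from becoming basic enough to scramble the methylene bridges or enolise the ketone, while the acetyl groups already in place make the freed phenols less prone to oxidation.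

Step 12
Reactants: 25 tri-O-benzyl trimer
Product: 26 (R)-1-{3,5-bis[(3-acetyl-2,6-dihydroxy-4-methoxy-5-methylphenyl)methyl]-2,4,6-trihydroxyphenyl}-2-methylbutan-1-one (CNP0201397.1)
Conditions: H2 (1 atm), Pd/C (10 wt % Pd), EtOAc–MeOH, rt
Reagents that add atoms: none
Why: Catalytic hydrogenolysis removes the three aryl benzyl ethers under neutral conditions, while the hydrogen-bonded ortho-hydroxyaryl ketones, the diarylmethane C–C bonds and the stereocentre are not expected to react at atmospheric pressure.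

Compound list
1 | (R)-2-methylbutanoic acid | CC[C@@H](C)C(O)=O | starting material
2 | phloroglucinol | Oc1cc(O)cc(O)c1 | starting material
3 | (R)-2-methylbutanoyl chloride | CC[C@@H](C)C(Cl)=O | intermediate
4 | (R)-2-methyl-1-(2,4,6-trihydroxyphenyl)butan-1-one | CC[C@@H](C)C(=O)c1c(O)cc(O)cc1O | intermediate
5 | (R)-1-{3,5-bis[chloro(methoxy)methyl]-2,4,6-trihydroxyphenyl}-2-methylbutan-1-one (chloro ether carbons undefined, lost on hydrolysis) | CC[C@@H](C)C(=O)c1c(O)c(C(Cl)OC)c(O)c(C(Cl)OC)c1O | intermediate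
6 | (R)-2,4,6-trihydroxy-5-(2-methylbutanoyl)benzene-1,3-dicarbaldehyde | CC[C@@H](C)C(=O)c1c(O)c(C=O)c(O)c(C=O)c1O | intermediate
7 | (R)-2,4,6-tris(benzyloxy)-5-(2-methylbutanoyl)benzene-1,3-dicarbaldehyde | CC[C@@H](C)C(=O)c1c(OCc2ccccc2)c(C=O)c(OCc2ccccc2)c(C=O)c1OCc1ccccc1 | intermediate
8 | cyclobutane-1,3-dione | O=C1CC(=O)C1 | starting material
9 | ring A core 7 with both CHO groups condensed to 2-arylidenecyclobutane-1,3-diones | CC[C@@H](C)C(=O)c1c(OCc2ccccc2)c(C=C2C(=O)CC2=O)c(OCc2ccccc2)c(C=C2C(=O)CC2=O)c1OCc1ccccc1 | intermediate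
10 | (R)-1-{2,4,6-tris(benzyloxy)-3,5-bis[(2-hydroxy-4-oxocyclobut-1-en-1-yl)methyl]phenyl}-2-methylbutan-1-one | CC[C@@H](C)C(=O)c1c(OCc2ccccc2)c(CC2=C(O)CC2=O)c(OCc2ccccc2)c(CC2=C(O)CC2=O)c1OCc1ccccc1 | intermediate
11 | (R)-1-{2,4,6-tris(benzyloxy)-3,5-bis[[4-oxo-2-(triisopropylsiloxy)cyclobut-1-en-1-yl]methyl]phenyl}-2-methylbutan-1-one | CC[C@@H](C)C(=O)c1c(OCc2ccccc2)c(CC2=C(O[Si](C(C)C)(C(C)C)C(C)C)CC2=O)c(OCc2ccccc2)c(CC2=C(O[Si](C(C)C)(C(C)C)C(C)C)CC2=O)c1OCc1ccccc1 | intermediate
12 | ethyl acetate | CCOC(C)=O | starting material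
13 | lithium 1,1-dibromoprop-1-en-2-olate | CC([O-])=C(Br)Br.[Li+] | intermediate
14 | lithium prop-1-yn-1-olate | CC#C[O-].[Li+] | intermediate
15 | 1-(triisopropylsiloxy)propyne | CC#CO[Si](C(C)C)(C(C)C)C(C)C | intermediate
16 | ring A core with two 2-(oxomethylidene)-3-(triisopropylsiloxy)but-3-enyl arms (siloxy vinylketenes) | CC[C@@H](C)C(=O)c1c(OCc2ccccc2)c(CC(=C=O)C(=C)O[Si](C(C)C)(C(C)C)C(C)C)c(OCc2ccccc2)c(CC(=C=O)C(=C)O[Si](C(C)C)(C(C)C)C(C)C)c1OCc1ccccc1 | intermediate
17 | ring A core with two [3-methyl-4-oxo-2-(triisopropylsiloxy)-1-[1-(triisopropylsiloxy)vinyl]cyclobut-2-en-1-yl]methyl arms (quaternary carbons undefined, transient) | CC[C@@H](C)C(=O)c1c(OCc2ccccc2)c(CC2(C(=C)O[Si](C(C)C)(C(C)C)C(C)C)C(=O)C(C)=C2O[Si](C(C)C)(C(C)C)C(C)C)c(OCc2ccccc2)c(CC2(C(=C)O[Si](C(C)C)(C(C)C)C(C)C)C(=O)C(C)=C2O[Si](C(C)C)(C(C)C)C(C)C)c1OCc1ccccc1 | intermediate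
18 | ring A core with two dienylketene arms, ketene and siloxyvinyl groups cis on the central double bond | CC[C@@H](C)C(=O)c1c(OCc2ccccc2)c(C/C(C(=C)O[Si](C(C)C)(C(C)C)C(C)C)=C(O[Si](C(C)C)(C(C)C)C(C)C)/C(C)=C=O)c(OCc2ccccc2)c(C/C(C(=C)O[Si](C(C)C)(C(C)C)C(C)C)=C(O[Si](C(C)C)(C(C)C)C(C)C)/C(C)=C=O)c1OCc1ccccc1 | intermediate
19 | ring A core with two cyclohexa-2,4-dienone arms (keto tautomer of 20, C5' as CH2) | CC[C@@H](C)C(=O)c1c(OCc2ccccc2)c(CC2=C(O[Si](C(C)C)(C(C)C)C(C)C)CC(=O)C(C)=C2O[Si](C(C)C)(C(C)C)C(C)C)c(OCc2ccccc2)c(CC2=C(O[Si](C(C)C)(C(C)C)C(C)C)CC(=O)C(C)=C2O[Si](C(C)C)(C(C)C)C(C)C)c1OCc1ccccc1 | intermediate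
20 | (R)-1-{2,4,6-tris(benzyloxy)-3,5-bis[[4-hydroxy-3-methyl-2,6-bis(triisopropylsiloxy)phenyl]methyl]phenyl}-2-methylbutan-1-one | CC[C@@H](C)C(=O)c1c(OCc2ccccc2)c(Cc2c(O[Si](C(C)C)(C(C)C)C(C)C)c(C)c(O)cc2O[Si](C(C)C)(C(C)C)C(C)C)c(OCc2ccccc2)c(Cc2c(O[Si](C(C)C)(C(C)C)C(C)C)c(C)c(O)cc2O[Si](C(C)C)(C(C)C)C(C)C)c1OCc1ccccc1 | intermediate
21 | 20 with iodine on C5' of rings B and C | CC[C@@H](C)C(=O)c1c(OCc2ccccc2)c(Cc2c(O[Si](C(C)C)(C(C)C)C(C)C)c(C)c(O)c(I)c2O[Si](C(C)C)(C(C)C)C(C)C)c(OCc2ccccc2)c(Cc2c(O[Si](C(C)C)(C(C)C)C(C)C)c(C)c(O)c(I)c2O[Si](C(C)C)(C(C)C)C(C)C)c1OCc1ccccc1 | intermediate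
22 | 21 with both C4' hydroxyls methylated | CC[C@@H](C)C(=O)c1c(OCc2ccccc2)c(Cc2c(O[Si](C(C)C)(C(C)C)C(C)C)c(C)c(OC)c(I)c2O[Si](C(C)C)(C(C)C)C(C)C)c(OCc2ccccc2)c(Cc2c(O[Si](C(C)C)(C(C)C)C(C)C)c(C)c(OC)c(I)c2O[Si](C(C)C)(C(C)C)C(C)C)c1OCc1ccccc1 | intermediate
23 | 22 with 1-ethoxyvinyl in place of each iodine | CC[C@@H](C)C(=O)c1c(OCc2ccccc2)c(Cc2c(O[Si](C(C)C)(C(C)C)C(C)C)c(C)c(OC)c(C(=C)OCC)c2O[Si](C(C)C)(C(C)C)C(C)C)c(OCc2ccccc2)c(Cc2c(O[Si](C(C)C)(C(C)C)C(C)C)c(C)c(OC)c(C(=C)OCC)c2O[Si](C(C)C)(C(C)C)C(C)C)c1OCc1ccccc1 | intermediate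
24 | (R)-1-{2,4,6-tris(benzyloxy)-3,5-bis[[3-acetyl-4-methoxy-5-methyl-2,6-bis(triisopropylsiloxy)phenyl]methyl]phenyl}-2-methylbutan-1-one | CC[C@@H](C)C(=O)c1c(OCc2ccccc2)c(Cc2c(O[Si](C(C)C)(C(C)C)C(C)C)c(C)c(OC)c(C(C)=O)c2O[Si](C(C)C)(C(C)C)C(C)C)c(OCc2ccccc2)c(Cc2c(O[Si](C(C)C)(C(C)C)C(C)C)c(C)c(OC)c(C(C)=O)c2O[Si](C(C)C)(C(C)C)C(C)C)c1OCc1ccccc1 | intermediate
25 | (R)-1-{3,5-bis[(3-acetyl-2,6-dihydroxy-4-methoxy-5-methylphenyl)methyl]-2,4,6-tris(benzyloxy)phenyl}-2-methylbutan-1-one | CC[C@@H](C)C(=O)c1c(OCc2ccccc2)c(Cc2c(O)c(C)c(OC)c(C(C)=O)c2O)c(OCc2ccccc2)c(Cc2c(O)c(C)c(OC)c(C(C)=O)c2O)c1OCc1ccccc1 | intermediate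
26 | (R)-1-{3,5-bis[(3-acetyl-2,6-dihydroxy-4-methoxy-5-methylphenyl)methyl]-2,4,6-trihydroxyphenyl}-2-methylbutan-1-one | CC[C@@H](C)C(=O)c1c(O)c(Cc2c(O)c(C)c(OC)c(C(C)=O)c2O)c(O)c(Cc2c(O)c(C)c(OC)c(C(C)=O)c2O)c1O | target

Total step count: 12.
Longest linear sequence: 11 steps (steps 1–5 and 7–12). Step 6 is a one-step side branch.

Steps most likely to fail

1. Step 7.
- Risk: The vinylogous silyl ester resonance may push the first ring opening to a temperature at which the ketene is diverted. Possible diversions are addition of phenol already formed, attack of a neighbouring benzyloxy oxygen followed by benzyl transfer, and dimerisation. Both arms must react cleanly in one molecule, so each loss counts twice.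
- Fallback (sets out from 4, comes back at 26): The side ring is made as a monomer and the bridges are formed last.
  - Commercial 1-(2,4,6-trihydroxy-3-methylphenyl)ethan-1-one F1 is protected with MOMCl and i-Pr2NEt at its two less hindered hydroxyls. This should give 1-[2-hydroxy-4,6-bis(methoxymethoxy)-3-methylphenyl]ethan-1-one F2.
  - The remaining chelated hydroxyl is methylated (MeI, K2CO3, DMF) to 1-[2-methoxy-4,6-bis(methoxymethoxy)-3-methylphenyl]ethan-1-one F3.
  - HCl in MeOH then frees 1-(4,6-dihydroxy-2-methoxy-3-methylphenyl)ethan-1-one F4.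
  - In parallel, 4 undergoes a twofold Mannich reaction (aqueous CH2O, Me2NH, EtOH) to (R)-1-{3,5-bis[(dimethylamino)methyl]-2,4,6-trihydroxyphenyl}-2-methylbutan-1-one F5.
  - Heating F5 with two equivalents of F4 in dioxane expels dimethylamine. The resulting ortho-quinone methides are trapped at the only free ring carbon of F4, which leads directly to 26.

2. Step 4.
- Risk: The four-membered dione may self-condense or ring-open before it condenses with the di-ortho-substituted aldehydes. A second dione may also add to the alkylidene before hydride transfer.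
- Fallback (sets out from 7, comes back at 10): The C–C bond is made by cationic benzylation in place of condensation and reduction.
  - NaBH4 in THF–MeOH at 0 °C should reduce only the two aldehydes, because the ketone is shielded by two ortho benzyloxy groups and its α-branch. The product is (R)-1-[2,4,6-tris(benzyloxy)-3,5-bis(hydroxymethyl)phenyl]-2-methylbutan-1-one F6.
  - F6 and 8 with catalytic TsOH in MeCN undergo dehydrative Friedel–Crafts-type benzylation of the enol at C2 through the trialkoxybenzyl cations. Any O-benzylated material re-ionises under the same conditions, so the mixture should drain to 10.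

3. Step 10.
- Risk: Oxidative addition of zerovalent palladium into the electron-rich C–I bonds, each flanked by two ortho substituents, may be slow, and protodeiodination may take over.
- Fallback (sets out from 20, comes back at 25): The acetyl groups are introduced by electrophilic acylation in place of cross-coupling.
  - 20 is methylated directly (MeI, K2CO3, acetone) to (R)-1-{2,4,6-tris(benzyloxy)-3,5-bis[[4-methoxy-3-methyl-2,6-bis(triisopropylsiloxy)phenyl]methyl]phenyl}-2-methylbutan-1-one F7.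
  - F7 is desilylated (Bu4NF, AcOH, THF) to (R)-1-{2,4,6-tris(benzyloxy)-3,5-bis[(2,6-dihydroxy-4-methoxy-3-methylphenyl)methyl]phenyl}-2-methylbutan-1-one F8.
  - F8 is C-acetylated at the only free carbon C5' by Friedel–Crafts acylation (Ac2O, BF3·OEt2, CH2Cl2, 0 °C to rt, aqueous NaOAc work-up) to give 25. The temperature is kept low to limit acid cleavage of the bridges and of the benzyl ethers.

Further compounds
F1 | step 7 | 1-(2,4,6-trihydroxy-3-methylphenyl)ethan-1-one (bought) | CC(=O)c1c(O)cc(O)c(C)c1O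
F2 | step 7 | 1-[2-hydroxy-4,6-bis(methoxymethoxy)-3-methylphenyl]ethan-1-one | CC(=O)c1c(O)c(C)c(OCOC)cc1OCOC
F3 | step 7 | 1-[2-methoxy-4,6-bis(methoxymethoxy)-3-methylphenyl]ethan-1-one | CC(=O)c1c(OC)c(C)c(OCOC)cc1OCOC
F4 | step 7 | 1-(4,6-dihydroxy-2-methoxy-3-methylphenyl)ethan-1-one | CC(=O)c1c(OC)c(C)c(O)cc1O
F5 | step 7 | (R)-1-{3,5-bis[(dimethylamino)methyl]-2,4,6-trihydroxyphenyl}-2-methylbutan-1-one | CC[C@@H](C)C(=O)c1c(O)c(CN(C)C)c(O)c(CN(C)C)c1O
F6 | step 4 | (R)-1-[2,4,6-tris(benzyloxy)-3,5-bis(hydroxymethyl)phenyl]-2-methylbutan-1-one | CC[C@@H](C)C(=O)c1c(OCc2ccccc2)c(CO)c(OCc2ccccc2)c(CO)c1OCc1ccccc1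
F7 | step 10 | (R)-1-{2,4,6-tris(benzyloxy)-3,5-bis[[4-methoxy-3-methyl-2,6-bis(triisopropylsiloxy)phenyl]methyl]phenyl}-2-methylbutan-1-one | CC[C@@H](C)C(=O)c1c(OCc2ccccc2)c(Cc2c(O[Si](C(C)C)(C(C)C)C(C)C)c(C)c(OC)cc2O[Si](C(C)C)(C(C)C)C(C)C)c(OCc2ccccc2)c(Cc2c(O[Si](C(C)C)(C(C)C)C(C)C)c(C)c(OC)cc2O[Si](C(C)C)(C(C)C)C(C)C)c1OCc1ccccc1
F8 | step 10 | (R)-1-{2,4,6-tris(benzyloxy)-3,5-bis[(2,6-dihydroxy-4-methoxy-3-methylphenyl)methyl]phenyl}-2-methylbutan-1-one | CC[C@@H](C)C(=O)c1c(OCc2ccccc2)c(Cc2c(O)c(C)c(OC)cc2O)c(OCc2ccccc2)c(Cc2c(O)c(C)c(OC)cc2O)c1OCc1ccccc1
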